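**Retrosynthetic overview**
- The acetate, the C4 carbinol and the C3 enol ether come from a bicyclo[3.2.1]oct-2-ene diosphenol (3-hydroxy-2-ene-4,8-dione), made by α-oxidation of the saturated 4,8-dione.
- The six-membered ring (formed second) is closed by intramolecular Michael addition of the cyclopentanone enolate onto a vinyl ketone anchored at the methoxy-bearing carbon; this fixes the allyl quaternary centre.
- The methoxy and allyl groups are put on a cyclopentanone β-keto ester by enolate hydroxylation/O-methylation and by dianion allylation.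
- The cyclopentanone (formed first) comes from the key intermolecular, amine-catalysed Michael addition of ethyl 4-bromoacetoacetate to 3,4,5-trimethoxycinnamaldehyde, followed in the flask by enamine alkylation; this sets the aryl and methyl centres.
- The enal is made from 3,4,5-trimethoxybenzaldehyde by Wittig olefination.

Assumption: Ar = 3,4,5-trimethoxyphenyl; monocyclic compounds carry cyclopentane locants, bicyclic ones the target's locants (C1 allyl bridgehead, C5 methoxy bridgehead, C8 bridging carbonyl); enolisable centres are drawn as the trans isomer, and centres marked "epimers" are carried as mixtures, unassigned in the SMILES, and destroyed later.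

**Step 1**
Reactants: 1 3,4,5-trimethoxybenzaldehyde; 2 (triphenylphosphoranylidene)acetaldehyde
Product: 3 (E)-3-Ar-prop-2-enal
Conditions: 2 (1.1 equiv), toluene, 80 °C
Reagents that add atoms: (triphenylphosphoranylidene)acetaldehyde, O=CC=P(c1ccccc1)(c1ccccc1)c1ccccc1
Why: Wittig olefination with the stabilised formyl ylide gives the (E)-enal and stops after one homologation because the product enal is the poorer electrophile.

**Step 2**
Reactants: 3 (E)-3-Ar-prop-2-enal; 4 ethyl 4-bromo-3-oxobutanoate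
Product: 6 ethyl (1R,4R,5S)-4-formyl-2-oxo-5-Ar-cyclopentane-1-carboxylate, via Michael adduct 5 (not isolated)
Conditions: (R)-2-[diphenyl(trimethylsilyloxy)methyl]pyrrolidine (20 mol%), K2CO3 (1.0 equiv), CHCl3, 4 → 23 °C
Reagents that add atoms: ethyl 4-bromo-3-oxobutanoate, CCOC(=O)CC(=O)CBr
Why: Iminium-activated intermolecular Michael addition of the β-keto ester carbon to the enal, on the face left open by the (R)-catalyst (sets the aryl centre, 5S), is followed by intramolecular enamine α-alkylation by the CH2Br group (domino Michael/α-alkylation), and the formyl and ester centres settle trans under the carbonate.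

**Step 3**
Reactants: 6 ethyl (1R,4R,5S)-4-formyl-2-oxo-5-Ar-cyclopentane-1-carboxylate; 7 ethane-1,2-dithiol
Product: 8 ethyl (1R,4R,5R)-4-(1,3-dithiolan-2-yl)-2-oxo-5-Ar-cyclopentane-1-carboxylate
Conditions: HS(CH2)2SH (1.2 equiv), BF3·OEt2 (0.2 equiv), CH2Cl2, −20 → 0 °C
Reagents that add atoms: ethane-1,2-dithiol, SCCS
Why: Lewis-acid thioacetalisation is much faster at the aldehyde than at the largely enolised β-keto ester carbonyl.

**Step 4**
Reactants: 8 ethyl (1R,4R,5R)-4-(1,3-dithiolan-2-yl)-2-oxo-5-Ar-cyclopentane-1-carboxylate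
Product: 9 ethyl (1R,4R,5S)-4-methyl-2-oxo-5-Ar-cyclopentane-1-carboxylate
Conditions: Raney Ni (excess, deactivated in refluxing acetone), EtOH, 50 °C
Reagents that add atoms: none
Why: Mozingo desulfurisation (C–S hydrogenolysis) turns the masked formyl group into the methyl group without touching a stereocentre, and the deactivated nickel spares the keto ester.

**Step 5**
Reactants: 9 ethyl (1R,4R,5S)-4-methyl-2-oxo-5-Ar-cyclopentane-1-carboxylate; 10 allyl bromide
Product: 11 ethyl (1R,3R,4S,5S)-3-allyl-4-methyl-2-oxo-5-Ar-cyclopentane-1-carboxylate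
Conditions: LiN(i-Pr)2 (2.2 equiv), THF, 0 °C; allyl bromide (1.05 equiv), 0 °C; then 1 M HCl
Reagents that add atoms: allyl bromide, C=CCBr
Why: Huckin–Weiler dianion alkylation, in which the more basic α'-carbanion of the β-keto ester dianion (next to the methyl-bearing carbon) is allylated; its configuration is reset in step 11.

**Step 6**
Reactants: 11 ethyl (1R,3R,4S,5S)-3-allyl-4-methyl-2-oxo-5-Ar-cyclopentane-1-carboxylate; 12 3-phenyl-2-(phenylsulfonyl)oxaziridine
Product: 13 ethyl (1R,3R,4S,5R)-3-allyl-1-hydroxy-4-methyl-2-oxo-5-Ar-cyclopentane-1-carboxylate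
Conditions: KN(SiMe3)2 (1.1 equiv), THF, −78 °C; 12 (1.3 equiv), −78 → −40 °C; then AcOH
Reagents that add atoms: 3-phenyl-2-(phenylsulfonyl)oxaziridine, O=S(=O)(N1OC1c2ccccc2)c3ccccc3
Why: Davis enolate hydroxylation of the β-keto ester enolate, the oxaziridine approaching anti to the adjacent aryl group so that OH is trans to aryl and the ester ends cis to it (1R).

**Step 7**
Reactants: 13 ethyl (1R,3R,4S,5R)-3-allyl-1-hydroxy-4-methyl-2-oxo-5-Ar-cyclopentane-1-carboxylate; 14 methyl trifluoromethanesulfonate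
Product: 15 ethyl (1R,3R,4S,5R)-3-allyl-1-methoxy-4-methyl-2-oxo-5-Ar-cyclopentane-1-carboxylate
Conditions: MeOTf (3 equiv), 2,6-di-tert-butyl-4-methylpyridine (4 equiv), CH2Cl2, 23 → 40 °C; aq. NaHCO3 wash
Reagents that add atoms: methyl trifluoromethanesulfonate, COS(=O)(=O)C(F)(F)F
Why: O-alkylation of the hindered tertiary alcohol with a powerful methylating agent and a non-nucleophilic base, conditions that neither enolise the ketone nor trigger retro-Claisen cleavage.

**Step 8**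
Reactants: 15 ethyl (1R,3R,4S,5R)-3-allyl-1-methoxy-4-methyl-2-oxo-5-Ar-cyclopentane-1-carboxylate
Product: 16 (2S,3R,4R,5R)-5-allyl-2-(hydroxymethyl)-2-methoxy-4-methyl-3-Ar-cyclopentan-1-ol (C1 epimers)
Conditions: LiAlH4 (2.5 equiv), THF, 0 °C; H2O, 15% aq. NaOH
Reagents that add atoms: none
Why: Hydride reduction of both the ketone and the ester, with the isolated alkene and the ethers inert; the new ring carbinol is re-oxidised in step 11.

**Step 9**
Reactants: 16 (2S,3R,4R,5R)-5-allyl-2-(hydroxymethyl)-2-methoxy-4-methyl-3-Ar-cyclopentan-1-ol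
Product: 17 (1R,3R,4R,5R)-3-allyl-2-hydroxy-1-methoxy-4-methyl-5-Ar-cyclopentane-1-carbaldehyde (C2 epimers)
Conditions: 2,2,6,6-tetramethylpiperidin-1-oxyl (TEMPO, 0.1 equiv), PhI(OAc)2 (1.1 equiv), CH2Cl2, 23 °C
Reagents that add atoms: none
Why: Oxoammonium (TEMPO) oxidation takes the primary alcohol much faster than the hindered secondary one and stops at the aldehyde, which has no α-hydrogen.

**Step 10**
Reactants: 17 (1R,3R,4R,5R)-3-allyl-2-hydroxy-1-methoxy-4-methyl-5-Ar-cyclopentane-1-carbaldehyde; 18 vinylmagnesium bromide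
Product: 19 (2S,3R,4R,5R)-5-allyl-2-(1-hydroxyprop-2-en-1-yl)-2-methoxy-4-methyl-3-Ar-cyclopentan-1-ol (both carbinol centres epimers)
Conditions: CH2=CHMgBr (2.5 equiv), THF, −78 → −20 °C; then 1 M HCl, 0 °C
Reagents that add atoms: vinylmagnesium bromide, C=C[Mg]Br
Why: Grignard 1,2-addition to the non-enolisable aldehyde after the first equivalent has deprotonated the free hydroxyl; both carbinol centres are oxidised away in the next step.

**Step 11**
Reactants: 19 (2S,3R,4R,5R)-5-allyl-2-(1-hydroxyprop-2-en-1-yl)-2-methoxy-4-methyl-3-Ar-cyclopentan-1-ol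
Product: 21 (1S,5S,6R,7S)-1-allyl-5-methoxy-7-methyl-6-Ar-bicyclo[3.2.1]octane-4,8-dione, via vinyl ketone 20 (not isolated)
Conditions: Dess–Martin periodinane (3 equiv), CH2Cl2, 0 → 23 °C; crude 20 added to LiN(SiMe3)2 (1.1 equiv), THF, −78 → 0 °C; then AcOH
Reagents that add atoms: none
Why: Dess–Martin oxidation of both alcohols gives the keto vinyl ketone, whose only possible enolate (at the allyl-bearing carbon) closes the six-membered ring by intramolecular 6-endo Michael addition; the acceptor is tethered to the methoxy-bearing carbon and can reach only the face cis to it, which fixes the quaternary centre as 1S.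

**Step 12**
Reactants: 21 (1S,5S,6R,7S)-1-allyl-5-methoxy-7-methyl-6-Ar-bicyclo[3.2.1]octane-4,8-dione; 12 3-phenyl-2-(phenylsulfonyl)oxaziridine
Product: 22 (1R,5R,6R,7S)-1-allyl-3-hydroxy-5-methoxy-7-methyl-6-Ar-bicyclo[3.2.1]octane-4,8-dione (C3 epimers)
Conditions: KN(SiMe3)2 (1.1 equiv), THF, −78 °C; 12 (1.3 equiv), −78 °C; then AcOH
Reagents that add atoms: 3-phenyl-2-(phenylsulfonyl)oxaziridine, O=S(=O)(N1OC1c2ccccc2)c3ccccc3
Why: The dione has a single enolisable position (C3, both α-carbons of C8 being bridgeheads), and Davis hydroxylation of that enolate installs the C3 oxygen; the carbinol configuration is irrelevant.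

**Step 13**
Reactants: 22 (1R,5R,6R,7S)-1-allyl-3-hydroxy-5-methoxy-7-methyl-6-Ar-bicyclo[3.2.1]octane-4,8-dione
Product: 24 (1S,5R,6R,7S)-1-allyl-3-hydroxy-5-methoxy-7-methyl-6-Ar-bicyclo[3.2.1]oct-2-ene-4,8-dione, via 3,4-dione 23 (not isolated)
Conditions: Dess–Martin periodinane (1.5 equiv), CH2Cl2, 23 °C
Reagents that add atoms: none
Why: Dess–Martin oxidation of the acyloin gives the 1,2-diketone, which can enolise only toward C2 (C5 has no hydrogen) and so tautomerises to one diosphenol.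

**Step 14**
Reactants: 24 (1S,5R,6R,7S)-1-allyl-3-hydroxy-5-methoxy-7-methyl-6-Ar-bicyclo[3.2.1]oct-2-ene-4,8-dione; 25 dimethyl sulfate
Product: 26 (1S,5R,6R,7S)-1-allyl-3,5-dimethoxy-7-methyl-6-Ar-bicyclo[3.2.1]oct-2-ene-4,8-dione
Conditions: Me2SO4 (1.5 equiv), K2CO3 (2 equiv), acetone, 23 → 50 °C
Reagents that add atoms: dimethyl sulfate, COS(=O)(=O)OC
Why: Williamson-type O-methylation of the acidic diosphenol with a hard electrophile and a mild base fixes the C2=C3 enol ether without C-alkylation or retro-Claisen cleavage.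

**Step 15**
Reactants: 26 (1S,5R,6R,7S)-1-allyl-3,5-dimethoxy-7-methyl-6-Ar-bicyclo[3.2.1]oct-2-ene-4,8-dione
Product: 27 (1S,4R,5S,6R,7S)-1-allyl-4-hydroxy-3,5-dimethoxy-7-methyl-6-Ar-bicyclo[3.2.1]oct-2-en-8-one
Conditions: NaBH4 (1.0 equiv), CeCl3·7H2O (1.1 equiv), MeOH, −78 °C
Reagents that add atoms: none
Why: Luche reduction is expected to favour the enone carbonyl (1,2-addition) over the bridging ketone flanked by two quaternary carbons, and hydride should arrive from the exo face (the C8 side) because the endo face is covered by the C6 aryl group, giving the 4R alcohol.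

**Step 16**
Reactants: 27 (1S,4R,5S,6R,7S)-1-allyl-4-hydroxy-3,5-dimethoxy-7-methyl-6-Ar-bicyclo[3.2.1]oct-2-en-8-one; 28 acetic anhydride
Product: 29 (1S,4R,5S,6R,7S)-1-allyl-3,5-dimethoxy-7-methyl-8-oxo-6-Ar-bicyclo[3.2.1]oct-2-en-4-yl acetate (CNP0181407.1)
Conditions: Ac2O (3 equiv), pyridine, 4-(dimethylamino)pyridine (0.1 equiv), CH2Cl2, 0 → 23 °C
Reagents that add atoms: acetic anhydride, CC(=O)OC(C)=O
Why: Nucleophile-catalysed acylation of the only free hydroxyl group, with retention at C4.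

**Compound list**
1 | 3,4,5-trimethoxybenzaldehyde | COc1cc(C=O)cc(OC)c1OC | starting material
2 | (triphenylphosphoranylidene)acetaldehyde | O=CC=P(c1ccccc1)(c1ccccc1)c1ccccc1 | starting material
3 | (E)-3-(3,4,5-trimethoxyphenyl)prop-2-enal | O=C/C=C/c1cc(OC)c(OC)c(OC)c1 | intermediate
4 | ethyl 4-bromo-3-oxobutanoate | CCOC(=O)CC(=O)CBr | starting material
5 | ethyl 4-bromo-3-oxo-2-[(1S)-3-oxo-1-(3,4,5-trimethoxyphenyl)propyl]butanoate (C2 epimers) | CCOC(=O)C(C(=O)CBr)[C@H](CC=O)c1cc(OC)c(OC)c(OC)c1 | intermediate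
6 | ethyl (1R,4R,5S)-4-formyl-2-oxo-5-(3,4,5-trimethoxyphenyl)cyclopentane-1-carboxylate | CCOC(=O)[C@H]1C(=O)C[C@@H](C=O)[C@@H]1c2cc(OC)c(OC)c(OC)c2 | intermediate
7 | ethane-1,2-dithiol | SCCS | starting material
8 | ethyl (1R,4R,5R)-4-(1,3-dithiolan-2-yl)-2-oxo-5-(3,4,5-trimethoxyphenyl)cyclopentane-1-carboxylate | CCOC(=O)[C@H]1C(=O)C[C@@H](C2SCCS2)[C@@H]1c3cc(OC)c(OC)c(OC)c3 | intermediate
9 | ethyl (1R,4R,5S)-4-methyl-2-oxo-5-(3,4,5-trimethoxyphenyl)cyclopentane-1-carboxylate | CCOC(=O)[C@H]1C(=O)C[C@@H](C)[C@@H]1c2cc(OC)c(OC)c(OC)c2 | intermediate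
10 | allyl bromide | C=CCBr | starting material
11 | ethyl (1R,3R,4S,5S)-3-allyl-4-methyl-2-oxo-5-(3,4,5-trimethoxyphenyl)cyclopentane-1-carboxylate | CCOC(=O)[C@H]1C(=O)[C@H](CC=C)[C@@H](C)[C@@H]1c2cc(OC)c(OC)c(OC)c2 | intermediate
12 | 3-phenyl-2-(phenylsulfonyl)oxaziridine (racemic) | O=S(=O)(N1OC1c2ccccc2)c3ccccc3 | starting material
13 | ethyl (1R,3R,4S,5R)-3-allyl-1-hydroxy-4-methyl-2-oxo-5-(3,4,5-trimethoxyphenyl)cyclopentane-1-carboxylate | CCOC(=O)[C@]1(O)C(=O)[C@H](CC=C)[C@@H](C)[C@@H]1c2cc(OC)c(OC)c(OC)c2 | intermediate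
14 | methyl trifluoromethanesulfonate | COS(=O)(=O)C(F)(F)F | starting material
15 | ethyl (1R,3R,4S,5R)-3-allyl-1-methoxy-4-methyl-2-oxo-5-(3,4,5-trimethoxyphenyl)cyclopentane-1-carboxylate | CCOC(=O)[C@]1(OC)C(=O)[C@H](CC=C)[C@@H](C)[C@@H]1c2cc(OC)c(OC)c(OC)c2 | intermediate
16 | (2S,3R,4R,5R)-5-allyl-2-(hydroxymethyl)-2-methoxy-4-methyl-3-(3,4,5-trimethoxyphenyl)cyclopentan-1-ol (C1 epimers) | OC[C@]1(OC)C(O)[C@H](CC=C)[C@@H](C)[C@@H]1c2cc(OC)c(OC)c(OC)c2 | intermediate
17 | (1R,3R,4R,5R)-3-allyl-2-hydroxy-1-methoxy-4-methyl-5-(3,4,5-trimethoxyphenyl)cyclopentane-1-carbaldehyde (C2 epimers) | O=C[C@]1(OC)C(O)[C@H](CC=C)[C@@H](C)[C@@H]1c2cc(OC)c(OC)c(OC)c2 | intermediate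
18 | vinylmagnesium bromide | C=C[Mg]Br | starting material
19 | (2S,3R,4R,5R)-5-allyl-2-(1-hydroxyprop-2-en-1-yl)-2-methoxy-4-methyl-3-(3,4,5-trimethoxyphenyl)cyclopentan-1-ol (both carbinol centres epimers) | C=CC(O)[C@]1(OC)C(O)[C@H](CC=C)[C@@H](C)[C@@H]1c2cc(OC)c(OC)c(OC)c2 | intermediate
20 | (2S,3R,4S,5R)-2-acryloyl-5-allyl-2-methoxy-4-methyl-3-(3,4,5-trimethoxyphenyl)cyclopentan-1-one | C=CC(=O)[C@]1(OC)C(=O)[C@H](CC=C)[C@@H](C)[C@@H]1c2cc(OC)c(OC)c(OC)c2 | intermediate
21 | (1S,5S,6R,7S)-1-allyl-5-methoxy-7-methyl-6-(3,4,5-trimethoxyphenyl)bicyclo[3.2.1]octane-4,8-dione | C=CC[C@]12CCC(=O)[C@](OC)(C1=O)[C@@H](c3cc(OC)c(OC)c(OC)c3)[C@@H]2C | intermediate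
22 | (1R,5R,6R,7S)-1-allyl-3-hydroxy-5-methoxy-7-methyl-6-(3,4,5-trimethoxyphenyl)bicyclo[3.2.1]octane-4,8-dione (C3 epimers) | C=CC[C@]12CC(O)C(=O)[C@](OC)(C1=O)[C@@H](c3cc(OC)c(OC)c(OC)c3)[C@@H]2C | intermediate
23 | (1R,5R,6R,7S)-1-allyl-5-methoxy-7-methyl-6-(3,4,5-trimethoxyphenyl)bicyclo[3.2.1]octane-3,4,8-trione | C=CC[C@]12CC(=O)C(=O)[C@](OC)(C1=O)[C@@H](c3cc(OC)c(OC)c(OC)c3)[C@@H]2C | intermediate
24 | (1S,5R,6R,7S)-1-allyl-3-hydroxy-5-methoxy-7-methyl-6-(3,4,5-trimethoxyphenyl)bicyclo[3.2.1]oct-2-ene-4,8-dione | C=CC[C@]12C=C(O)C(=O)[C@](OC)(C1=O)[C@@H](c3cc(OC)c(OC)c(OC)c3)[C@@H]2C | intermediate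
25 | dimethyl sulfate | COS(=O)(=O)OC | starting material
26 | (1S,5R,6R,7S)-1-allyl-3,5-dimethoxy-7-methyl-6-(3,4,5-trimethoxyphenyl)bicyclo[3.2.1]oct-2-ene-4,8-dione | C=CC[C@]12C=C(OC)C(=O)[C@](OC)(C1=O)[C@@H](c3cc(OC)c(OC)c(OC)c3)[C@@H]2C | intermediate
27 | (1S,4R,5S,6R,7S)-1-allyl-4-hydroxy-3,5-dimethoxy-7-methyl-6-(3,4,5-trimethoxyphenyl)bicyclo[3.2.1]oct-2-en-8-one | C=CC[C@]12C=C(OC)[C@@H](O)[C@](OC)(C1=O)[C@@H](c3cc(OC)c(OC)c(OC)c3)[C@@H]2C | intermediate
28 | acetic anhydride | CC(=O)OC(C)=O | starting material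
29 | (1S,4R,5S,6R,7S)-1-allyl-3,5-dimethoxy-7-methyl-8-oxo-6-(3,4,5-trimethoxyphenyl)bicyclo[3.2.1]oct-2-en-4-yl acetate | C=CC[C@]12C=C(OC)[C@@H](OC(C)=O)[C@](OC)(C1=O)[C@@H](c1cc(OC)c(OC)c(OC)c1)[C@@H]2C | target

**Totals**
Total step count: 16. Longest linear sequence: 16 steps (fully linear from 1).

**Steps most likely to fail and their fallbacks**

Step 11 (oxidation and 6-endo Michael ring closure). The vinyl ketone may polymerise or fail to cyclise. The fallback makes the C1–C2 and C3–C4 bonds in the opposite order and sets out from 15. KOt-Bu (0.2 equiv) and tert-butyl acrylate in THF–t-BuOH at 0 °C add the only possible ketone enolate to the acrylate, anti to the neighbouring methyl group, to give ethyl (1R,3S,4S,5R)-3-allyl-3-(3-tert-butoxy-3-oxopropyl)-1-methoxy-4-methyl-2-oxo-5-Ar-cyclopentane-1-carboxylate F1. LiN(SiMe3)2 in THF (−78 → 0 °C) then closes the six-membered ring by Dieckmann (Claisen) condensation of the tert-butyl ester enolate on the ethyl ester, which only the epimer with the side chain cis to that ester can do, giving tert-butyl (1R,5S,6R,7S)-1-allyl-5-methoxy-7-methyl-4,8-dioxo-6-Ar-bicyclo[3.2.1]octane-3-carboxylate F2. p-Toluenesulfonic acid (0.1 equiv) in toluene at 90 °C cleaves the tert-butyl ester to (1R,5S,6R,7S)-1-allyl-5-methoxy-7-methyl-4,8-dioxo-6-Ar-bicyclo[3.2.1]octane-3-carboxylic acid F3, which decarboxylates in the flask, and the route is rejoined at 21. The facial selectivity of this intermolecular Michael addition is less secure than the tethered closure, which is why it is the fallback and not the main line.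

Step 12 (strong-base enolate oxidation of the strained, non-enolisable 1,3-dione). Retro-Claisen cleavage or over-oxidation may occur. The fallback introduces the C3 oxygen without a metal enolate and sets out from 21. tert-Butoxybis(dimethylamino)methane in toluene at 80 °C condenses at C3 to give (1R,5R,6R,7S,E)-1-allyl-3-[(dimethylamino)methylidene]-5-methoxy-7-methyl-6-Ar-bicyclo[3.2.1]octane-4,8-dione F4. Singlet oxygen (O2, hν, tetraphenylporphyrin as sensitiser, CH2Cl2, −78 °C) cleaves the enamine double bond through a dioxetane to the trione 23, which enolises, and the route is rejoined at 24; steps 12 and 13 are skipped.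

Step 15 (chemo- and face-selective reduction of the C4 ketone beside the C8 ketone). If the C8 ketone is also reduced, the fallback gives up selection at the hydride stage and sets out from 26. Excess NaBH4 with CeCl3·7H2O in MeOH at 0 °C reduces both ketones to (1S,4R,5R,6R,7S)-1-allyl-3,5-dimethoxy-7-methyl-6-Ar-bicyclo[3.2.1]oct-2-ene-4,8-diol (C8 epimers) F5. Ac2O (1.1 equiv) in pyridine at 0 °C acetylates only the allylic C4 hydroxyl, the C8 hydroxyl lying between two quaternary carbons, to give (1S,4R,5R,6R,7S)-1-allyl-8-hydroxy-3,5-dimethoxy-7-methyl-6-Ar-bicyclo[3.2.1]oct-2-en-4-yl acetate (C8 epimers) F6. Dess–Martin periodinane in CH2Cl2 re-oxidises C8, and the route comes back at the target 29.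

**Further compounds**
F1 | step 11 | ethyl (1R,3S,4S,5R)-3-allyl-3-(3-tert-butoxy-3-oxopropyl)-1-methoxy-4-methyl-2-oxo-5-(3,4,5-trimethoxyphenyl)cyclopentane-1-carboxylate | CCOC(=O)[C@]1(OC)C(=O)[C@](CC=C)(CCC(=O)OC(C)(C)C)[C@@H](C)[C@@H]1c2cc(OC)c(OC)c(OC)c2
F2 | step 11 | tert-butyl (1R,5S,6R,7S)-1-allyl-5-methoxy-7-methyl-4,8-dioxo-6-(3,4,5-trimethoxyphenyl)bicyclo[3.2.1]octane-3-carboxylate (C3 epimers) | C=CC[C@]12CC(C(=O)OC(C)(C)C)C(=O)[C@](OC)(C1=O)[C@@H](c3cc(OC)c(OC)c(OC)c3)[C@@H]2C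
F3 | step 11 | (1R,5S,6R,7S)-1-allyl-5-methoxy-7-methyl-4,8-dioxo-6-(3,4,5-trimethoxyphenyl)bicyclo[3.2.1]octane-3-carboxylic acid (C3 epimers) | C=CC[C@]12CC(C(=O)O)C(=O)[C@](OC)(C1=O)[C@@H](c3cc(OC)c(OC)c(OC)c3)[C@@H]2C
F4 | step 12 | (1R,5R,6R,7S,E)-1-allyl-3-[(dimethylamino)methylidene]-5-methoxy-7-methyl-6-(3,4,5-trimethoxyphenyl)bicyclo[3.2.1]octane-4,8-dione | C=CC[C@]12C/C(=C\N(C)C)C(=O)[C@](OC)(C1=O)[C@@H](c3cc(OC)c(OC)c(OC)c3)[C@@H]2C
F5 | step 15 | (1S,4R,5R,6R,7S)-1-allyl-3,5-dimethoxy-7-methyl-6-(3,4,5-trimethoxyphenyl)bicyclo[3.2.1]oct-2-ene-4,8-diol (C8 epimers) | C=CC[C@]12C=C(OC)[C@@H](O)[C@](OC)(C1O)[C@@H](c3cc(OC)c(OC)c(OC)c3)[C@@H]2C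
F6 | step 15 | (1S,4R,5R,6R,7S)-1-allyl-8-hydroxy-3,5-dimethoxy-7-methyl-6-(3,4,5-trimethoxyphenyl)bicyclo[3.2.1]oct-2-en-4-yl acetate (C8 epimers) | C=CC[C@]12C=C(OC)[C@@H](OC(C)=O)[C@](OC)(C1O)[C@@H](c3cc(OC)c(OC)c(OC)c3)[C@@H]2C
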